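Ring A is disconnected at C4–C5. The gem-dimethyl carbon C4 sits on C5, which is α to the oxygenated C6 (a ketone during the synthesis), and quaternary C10 is β to it. A ring B cyclohexenone therefore receives the C1–C4 chain by asymmetric conjugate addition (setting C10), and the trapped C5=C6 silyl enol ether is alkylated intramolecularly by the C4 tertiary cation released from a chloride. In one operation this forges C4–C5, closes ring A and creates C5, giving 4,4,10-trimethyl-trans-decal-6-one after equilibration. The precursor is a 3-methyl-3-(4-chloro-4-methylpentyl)cyclohexenyl silyl ether. C8, C9, C6 and the linalool-derived side chain follow by enone chemistry.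

Key step: step 3

Remark 1: bicyclic compounds carry labdane numbering (ring A C1–C5/C10, ring B C5–C10, C20 on C10); α is the face opposite C20.
Remark 2: the target is the 6α-angelate of (13R)-labd-14-ene-6α,8α,13-triol; C13 has the configuration of (R)-linalool.
Remark 3: cleaving linalool at its trisubstituted alkene leaves one CH2 too many for C11–C13, so that carbon is excised by decarboxylative iodination (steps 10 and 11).
Remark 4: ring closure at C5 and alkylation at C9 are both expected to give the unwanted epimer first; each centre is α to a ketone and is corrected by base equilibration (steps 3 and 13).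

Step 1
Reactants: 1 5-bromo-2-methylpent-2-ene
Product: 2 1-bromo-4-chloro-4-methylpentane
Conditions: HCl (gas), CH2Cl2, −20 to 0 °C
Reagents that add atoms: hydrogen chloride, Cl
Why: Markovnikov hydrochlorination of the trisubstituted alkene through the tertiary cation should give the tertiary chloride while the primary bromide is untouched.

Step 2
Reactants: 2 1-bromo-4-chloro-4-methylpentane; 3 3-methylcyclohex-2-en-1-one
Product: 6 tert-butyl{[(3S)-3-(4-chloro-4-methylpentyl)-3-methylcyclohex-1-en-1-yl]oxy}dimethylsilane, via Grignard reagent 4 (not isolated), via bromomagnesium enolate 5 (not isolated)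
Conditions: Mg, Et2O, 0 to 20 °C; then 3, Cu(OTf)2 (3 mol %), chiral imidazolinium chloride (NHC precursor, 4 mol %), Et2O, −30 °C; then TBSOTf, Et3N, DMPU, −30 °C to rt
Reagents that add atoms: tert-butyldimethylsilyl trifluoromethanesulfonate, CC(C)(C)[Si](C)(C)OS(=O)(=O)C(F)(F)F
Why: Magnesium should insert into the primary C–Br bond much faster than into the tertiary C–Cl bond, the copper–NHC-catalysed asymmetric conjugate addition of the Grignard reagent creates quaternary C10 (ligand enantiomer chosen to deliver the chain to the face that gives the S centre), and O-silylation of the magnesium enolate before any proton transfer fixes the enol double bond at C5=C6.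

Step 3
Reactants: 6 tert-butyl{[(3S)-3-(4-chloro-4-methylpentyl)-3-methylcyclohex-1-en-1-yl]oxy}dimethylsilane
Product: 8 4,4,10-trimethyl-trans-decal-6-one (5α-H; 10β-CH3), via cis-decalone 7 (not isolated)
Conditions: TiCl4 (1.1 equiv), CH2Cl2 (0.01 M), −78 °C; aq NaHCO3; then NaOMe, MeOH, rt
Reagents that add atoms: none
Why: TiCl4 abstracts chloride from C4 and the tertiary cation is captured by C5 of the C5=C6 enol ether, after which the silyloxycarbenium ion collapses to the C6 ketone and TBSCl. This is the Lewis-acid SN1 α-tert-alkylation of silyl enol ethers by tert-alkyl chlorides (Mukaiyama-type), run here within one molecule. Ring A closes in a 6-(enolexo)-exo-tet mode through a chair in which the C1–C4 tether leaves C10 pseudo-equatorially and the C10 methyl is pseudo-axial, so bonding occurs on the enol face anti to that methyl and the cis-fused ketone 7 is expected first. C5 is then an enolisable methine next to C6=O, and methoxide equilibration should move it to the trans ring fusion, so the C10 centre from step 2 controls C5. Attack through C5 and not C7 is secured by the regiodefined enol ether, and cation capture must beat proton loss, which high dilution, −78 °C and the six-membered transition state favour.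

Step 4
Reactants: 8 4,4,10-trimethyl-trans-decal-6-one
Product: 9 4,4,10-trimethyl-trans-decal-7-en-6-one
Conditions: IBX, DMSO/toluene, 70 °C
Reagents that add atoms: none
Why: IBX dehydrogenation of the ketone can only introduce the C7=C8 double bond, because on the other side C5 is flanked by quaternary C4 and C10, and C5 keeps its preferred trans configuration.

Step 5
Reactants: 9 4,4,10-trimethyl-trans-decal-7-en-6-one
Product: 10 7α,8α-epoxy-4,4,10-trimethyl-trans-decal-6-one
Conditions: 30% H2O2, NaOH, MeOH, 0 °C to rt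
Reagents that add atoms: hydrogen peroxide, OO
Why: Weitz–Scheffer nucleophilic epoxidation of the enone, with hydroperoxide expected to add to C8 anti to the axial C10 methyl; the epoxide configuration is inconsequential because C8 becomes a carbonyl carbon in step 7.

Step 6
Reactants: 10 7α,8α-epoxy-4,4,10-trimethyl-trans-decal-6-one
Product: 11 4,4,10-trimethyl-trans-decal-6-en-8α-ol
Conditions: N2H4·H2O, AcOH (cat.), MeOH, 0 °C to rt
Reagents that add atoms: none
Why: Wharton transposition, in which the C6 hydrazone opens the epoxide to an allylic diazene that loses N2, moving the oxygen from C6 to C8 and placing the alkene at C6=C7.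

Step 7
Reactants: 11 4,4,10-trimethyl-trans-decal-6-en-8α-ol
Product: 12 4,4,10-trimethyl-trans-decal-6-en-8-one
Conditions: Dess–Martin periodinane, CH2Cl2, rt
Reagents that add atoms: none
Why: Dess–Martin oxidation of the secondary allylic alcohol gives the transposed enone, in which C7 is an sp2 carbon so that only C9 can be enolised kinetically.

Step 8
Reactants: 13 (R)-linalool
Product: 14 (3R)-3,7-dimethyl-3-(triethylsilyloxy)octa-1,6-diene
Conditions: TESOTf, 2,6-lutidine, CH2Cl2, −78 to 0 °C
Reagents that add atoms: triethylsilyl trifluoromethanesulfonate, CC[Si](CC)(CC)OS(=O)(=O)C(F)(F)F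
Why: Silylation of the tertiary allylic alcohol with the silyl triflate protects the future C13 carbinol without touching its stereocentre.

Step 9
Reactants: 14 (3R)-3,7-dimethyl-3-(triethylsilyloxy)octa-1,6-diene
Product: 16 (4R)-4-methyl-4-(triethylsilyloxy)hex-5-enal, via ozonide 15 (not isolated)
Conditions: O3, CH2Cl2, −78 °C (Sudan Red 7B end point); then PPh3, −78 °C to rt
Reagents that add atoms: ozone, [O-][O+]=O
Why: Ozonolysis should be selective for the electron-rich trisubstituted alkene over the hindered, inductively deactivated vinyl group when the dye end point is respected, and reductive work-up gives the aldehyde.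

Step 10
Reactants: 16 (4R)-4-methyl-4-(triethylsilyloxy)hex-5-enal
Product: 17 (4R)-4-methyl-4-(triethylsilyloxy)hex-5-enoic acid
Conditions: NaClO2, NaH2PO4, 2-methylbut-2-ene, t-BuOH/H2O, 0 °C to rt
Reagents that add atoms: sodium chlorite, [Na+].[O-]Cl=O
Why: Pinnick oxidation converts the aldehyde into the acid under buffered conditions that spare the vinyl group and the tertiary silyl ether.

Step 11
Reactants: 17 (4R)-4-methyl-4-(triethylsilyloxy)hex-5-enoic acid
Product: 19 (3R)-5-iodo-3-methyl-3-(triethylsilyloxy)pent-1-ene, via thiohydroxamate ester 18 (not isolated)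
Conditions: N-hydroxypyridine-2-thione, DCC, DMAP (cat.), CH2Cl2, rt, dark; then CHI3, visible light, rt
Reagents that add atoms: iodoform, IC(I)I
Why: Barton decarboxylative iodination excises the carboxyl carbon; the primary radical can only cyclise onto the vinyl group in slow 4-exo or 5-endo modes and instead abstracts iodine from iodoform, giving the C11–C16 unit with C13 unchanged.

Step 12
Reactants: 12 4,4,10-trimethyl-trans-decal-6-en-8-one; 19 (3R)-5-iodo-3-methyl-3-(triethylsilyloxy)pent-1-ene
Product: 21 (9βH,13R)-13-(triethylsilyloxy)-17-norlabda-6,14-dien-8-one (side chain 9α), via lithium dienolate 20 (not isolated)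
Conditions: LiN(i-Pr)2, THF, −78 °C; then 19, DMPU, −78 to 0 °C
Reagents that add atoms: none
Why: Kinetic deprotonation at C9, the only α' position, gives the cross-conjugated dienolate, and its SN2 alkylation by the primary iodide should occur on the α face anti to the C10 methyl, so the chain enters axially and the C9 epimer of the natural series is expected (corrected in step 13).

Step 13
Reactants: 21 (9βH,13R)-13-(triethylsilyloxy)-17-norlabda-6,14-dien-8-one
Product: 23 (13R)-6α,7α-epoxy-13-(triethylsilyloxy)-17-norlabd-14-en-8-one (9α-H), via 9-epi epoxy ketone 22 (not isolated)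
Conditions: 30% H2O2, NaOH, MeOH, 0 °C; then DBU, toluene, 60 °C
Reagents that add atoms: hydrogen peroxide, OO
Why: In this Weitz–Scheffer epoxidation hydroperoxide should add to C6 from the α face because the β face is screened by the axial C10 and C4β methyls, which fixes the 6α C–O bond; DBU then equilibrates C9, the only enolisable centre, and the chain should move to the equatorial β position away from the α-epoxide oxygen and H-5α.

Step 14
Reactants: 23 (13R)-6α,7α-epoxy-13-(triethylsilyloxy)-17-norlabd-14-en-8-one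
Product: 24 (13R)-6α-hydroxy-13-(triethylsilyloxy)-17-norlabd-14-en-8-one
Conditions: SmI2, THF/MeOH, −90 °C
Reagents that add atoms: none
Why: Reductive opening of the α,β-epoxy ketone: SmI2 forms the ketyl, the adjacent C7–O bond is cleaved and the samarium enolate is protonated at C7 by methanol, so the C6–O bond and its α configuration are retained.

Step 15
Reactants: 24 (13R)-6α-hydroxy-13-(triethylsilyloxy)-17-norlabd-14-en-8-one
Product: 25 (13R)-6α,13-bis(triethylsilyloxy)-17-norlabd-14-en-8-one
Conditions: TESCl, imidazole, DMF, rt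
Reagents that add atoms: chlorotriethylsilane, CC[Si](Cl)(CC)CC
Why: Silylation of the secondary 6α-hydroxyl removes the free β-hydroxy ketone, which could otherwise undergo retro-aldol cleavage or consume the titanium reagent of step 16.

Step 16
Reactants: 25 (13R)-6α,13-bis(triethylsilyloxy)-17-norlabd-14-en-8-one
Product: 26 (13R)-6α,13-bis(triethylsilyloxy)labda-8(17),14-diene
Conditions: Cp2TiMe2, toluene, 70 °C
Reagents that add atoms: dimethyltitanocene, C[Ti+2]C.c1cc[cH-]c1.c1cc[cH-]c1
Why: Petasis methylenation is non-basic, so the hindered C8 ketone is converted into the exocyclic alkene without enolisation at C9 or β-elimination of the 6α-silyloxy group.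

Step 17
Reactants: 26 (13R)-6α,13-bis(triethylsilyloxy)labda-8(17),14-diene
Product: 27 (13R)-8α,17-epoxy-6α,13-bis(triethylsilyloxy)labd-14-ene
Conditions: mCPBA, Na2HPO4, CH2Cl2, 0 °C
Reagents that add atoms: 3-chloroperoxybenzoic acid, OOC(=O)c1cccc(Cl)c1
Why: Prilezhaev epoxidation should prefer the 1,1-disubstituted C8=C17 alkene over the hindered vinyl group, and the peracid should approach from the α face because the axial C10 methyl screens the β face, placing the epoxide oxygen α (equatorial).

Step 18
Reactants: 27 (13R)-8α,17-epoxy-6α,13-bis(triethylsilyloxy)labd-14-ene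
Product: 28 (13R)-6α,13-bis(triethylsilyloxy)labd-14-en-8α-ol
Conditions: LiAlH4, THF, 0 °C to rt; aq sodium potassium tartrate
Reagents that add atoms: none
Why: Hydride opens the spiro epoxide by SN2 attack at the primary C17, leaving the 8α tertiary alcohol and the axial 8β methyl, while the silyl ethers survive.

Step 19
Reactants: 28 (13R)-6α,13-bis(triethylsilyloxy)labd-14-en-8α-ol
Product: 29 (13R)-labd-14-ene-6α,8α,13-triol
Conditions: Bu4NF, THF, rt to 40 °C
Reagents that add atoms: none
Why: Fluoride-mediated desilylation removes both triethylsilyl ethers under non-acidic conditions, which avoids ionisation of the tertiary allylic C13 alcohol.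

Step 20
Reactants: 29 (13R)-labd-14-ene-6α,8α,13-triol; 30 angelic acid
Product: 32 (13R)-6α-angeloyloxylabd-14-ene-8α,13-diol (CNP0203829.1), via mixed anhydride 31 (not isolated)
Conditions: 2,4,6-trichlorobenzoyl chloride, Et3N, toluene, rt; then 29, toluene, 75 °C
Reagents that add atoms: none
Why: Yamaguchi-type mixed-anhydride esterification should acylate the single secondary hydroxyl (6α, equatorial) while the two tertiary alcohols stay inert, and the DMAP-free conditions avoid Z to E isomerisation of the angelate.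

Compound list
1 | 5-bromo-2-methylpent-2-ene | CC(C)=CCCBr | starting material
2 | 1-bromo-4-chloro-4-methylpentane | CC(C)(Cl)CCCBr | intermediate
3 | 3-methylcyclohex-2-en-1-one | CC1=CC(=O)CCC1 | starting material
4 | (4-chloro-4-methylpentyl)magnesium bromide | CC(C)(Cl)CCC[Mg]Br | intermediate
5 | bromomagnesium (3S)-3-(4-chloro-4-methylpentyl)-3-methylcyclohex-1-en-1-olate | CC(C)(Cl)CCC[C@]1(C)CCCC(O[Mg]Br)=C1 | intermediate
6 | tert-butyl{[(3S)-3-(4-chloro-4-methylpentyl)-3-methylcyclohex-1-en-1-yl]oxy}dimethylsilane | CC(C)(Cl)CCC[C@]1(C)CCCC(O[Si](C)(C)C(C)(C)C)=C1 | intermediate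
7 | 4,4,10-trimethyl-cis-decal-6-one (5β-H, 10β-CH3) | C1[C@@]2(C)CCCC(C)(C)[C@H]2C(=O)CC1 | intermediate
8 | 4,4,10-trimethyl-trans-decal-6-one (5α-H, 10β-CH3), i.e. (4aR,8aS)-4a,8,8-trimethyloctahydronaphthalen-1(2H)-one | C1[C@@]2(C)CCCC(C)(C)[C@@H]2C(=O)CC1 | intermediate
9 | 4,4,10-trimethyl-trans-decal-7-en-6-one | C1[C@@]2(C)CCCC(C)(C)[C@@H]2C(=O)C=C1 | intermediate
10 | 7α,8α-epoxy-4,4,10-trimethyl-trans-decal-6-one | C1[C@@]2(C)CCCC(C)(C)[C@@H]2C(=O)[C@H]3O[C@H]31 | intermediate
11 | 4,4,10-trimethyl-trans-decal-6-en-8α-ol | C1[C@@]2(C)CCCC(C)(C)[C@@H]2C=C[C@H]1O | intermediate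
12 | 4,4,10-trimethyl-trans-decal-6-en-8-one | C1[C@@]2(C)CCCC(C)(C)[C@@H]2C=CC1=O | intermediate
13 | (R)-linalool | C=C[C@](C)(O)CCC=C(C)C | starting material
14 | (3R)-3,7-dimethyl-3-(triethylsilyloxy)octa-1,6-diene | C=C[C@](C)(O[Si](CC)(CC)CC)CCC=C(C)C | intermediate
15 | ozonide (3,3-dimethyl-1,2,4-trioxolane) of 14 at the trisubstituted alkene | C=C[C@](C)(O[Si](CC)(CC)CC)CCC1OOC(C)(C)O1 | intermediate
16 | (4R)-4-methyl-4-(triethylsilyloxy)hex-5-enal | C=C[C@](C)(O[Si](CC)(CC)CC)CCC=O | intermediate
17 | (4R)-4-methyl-4-(triethylsilyloxy)hex-5-enoic acid | C=C[C@](C)(O[Si](CC)(CC)CC)CCC(=O)O | intermediate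
18 | 2-thioxopyridin-1(2H)-yl (4R)-4-methyl-4-(triethylsilyloxy)hex-5-enoate | C=C[C@](C)(O[Si](CC)(CC)CC)CCC(=O)On1ccccc1=S | intermediate
19 | (3R)-5-iodo-3-methyl-3-(triethylsilyloxy)pent-1-ene | C=C[C@](C)(O[Si](CC)(CC)CC)CCI | intermediate
20 | lithium 8,9-dienolate of 12 (4,4,10-trimethyl-trans-decal-6,8-dien-8-olate) | [Li]OC1=C[C@@]2(C)CCCC(C)(C)[C@@H]2C=C1 | intermediate
21 | (9βH,13R)-13-(triethylsilyloxy)-17-norlabda-6,14-dien-8-one (side chain 9α) | C=C[C@](C)(O[Si](CC)(CC)CC)CC[C@H]1[C@@]2(C)CCCC(C)(C)[C@@H]2C=CC1=O | intermediate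
22 | (9βH,13R)-6α,7α-epoxy-13-(triethylsilyloxy)-17-norlabd-14-en-8-one | C=C[C@](C)(O[Si](CC)(CC)CC)CC[C@H]1[C@@]2(C)CCCC(C)(C)[C@@H]2[C@H]3O[C@H]3C1=O | intermediate
23 | (13R)-6α,7α-epoxy-13-(triethylsilyloxy)-17-norlabd-14-en-8-one (9α-H, side chain 9β) | C=C[C@](C)(O[Si](CC)(CC)CC)CC[C@@H]1[C@@]2(C)CCCC(C)(C)[C@@H]2[C@H]3O[C@H]3C1=O | intermediate
24 | (13R)-6α-hydroxy-13-(triethylsilyloxy)-17-norlabd-14-en-8-one | C=C[C@](C)(O[Si](CC)(CC)CC)CC[C@@H]1[C@@]2(C)CCCC(C)(C)[C@@H]2[C@@H](O)CC1=O | intermediate
25 | (13R)-6α,13-bis(triethylsilyloxy)-17-norlabd-14-en-8-one | C=C[C@](C)(O[Si](CC)(CC)CC)CC[C@@H]1[C@@]2(C)CCCC(C)(C)[C@@H]2[C@@H](O[Si](CC)(CC)CC)CC1=O | intermediate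
26 | (13R)-6α,13-bis(triethylsilyloxy)labda-8(17),14-diene | C=C[C@](C)(O[Si](CC)(CC)CC)CC[C@@H]1[C@@]2(C)CCCC(C)(C)[C@@H]2[C@@H](O[Si](CC)(CC)CC)CC1=C | intermediate
27 | (13R)-8α,17-epoxy-6α,13-bis(triethylsilyloxy)labd-14-ene | C=C[C@](C)(O[Si](CC)(CC)CC)CC[C@@H]1[C@@]2(C)CCCC(C)(C)[C@@H]2[C@@H](O[Si](CC)(CC)CC)C[C@]13CO3 | intermediate
28 | (13R)-6α,13-bis(triethylsilyloxy)labd-14-en-8α-ol | C=C[C@](C)(O[Si](CC)(CC)CC)CC[C@@H]1[C@@]2(C)CCCC(C)(C)[C@@H]2[C@@H](O[Si](CC)(CC)CC)C[C@@]1(C)O | intermediate
29 | (13R)-labd-14-ene-6α,8α,13-triol | C=C[C@](C)(O)CC[C@@H]1[C@@]2(C)CCCC(C)(C)[C@@H]2[C@@H](O)C[C@@]1(C)O | intermediate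
30 | angelic acid, (Z)-2-methylbut-2-enoic acid | C/C=C(/C)C(=O)O | starting material
31 | (Z)-2-methylbut-2-enoic 2,4,6-trichlorobenzoic anhydride | C/C=C(/C)C(=O)OC(=O)c1c(Cl)cc(Cl)cc1Cl | intermediate
32 | (13R)-6α-angeloyloxylabd-14-ene-8α,13-diol (5S,6S,8R,9R,10S,13R) | C=C[C@](C)(O)CC[C@@H]1[C@@]2(C)CCCC(C)(C)[C@@H]2[C@@H](OC(=O)/C(C)=C\C)C[C@@]1(C)O | target

Total step count: 20. Longest linear sequence: 16 steps (steps 1–7 and 12–20, from 1); the side-chain iodide 19 takes 4 steps (8–11).

Steps most likely to fail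

Step 3. Proton loss from the C4 cation and protodesilylation of the enol ether by the acid so released may outrun C4–C5 bond formation, or equilibration of the ring fusion may stall short of the trans isomer. The fallback sets out from enone 3 and returns at 8, closing ring A by carbonyl condensation instead of cation capture. The copper–NHC conjugate addition of step 2 is run with [3-(2-methyl-1,3-dioxolan-2-yl)propyl]magnesium chloride F1, made from commercial 2-(3-chloropropyl)-2-methyl-1,3-dioxolane and Mg. This gives the ketone acetal (3S)-3-methyl-3-[3-(2-methyl-1,3-dioxolan-2-yl)propyl]cyclohexan-1-one F2. Aqueous HCl in THF unmasks the diketone (3R)-3-methyl-3-(4-oxopentyl)cyclohexan-1-one F3. KOH in MeOH then effects aldol cyclodehydration of C5 onto the C4 carbonyl to give the bicyclic enone 4,10-dimethyl-decal-4-en-6-one F4. Me2CuLi with BF3·OEt2 adds the second methyl group at C4, and protonation at C5 followed by NaOMe equilibration gives 8.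

Step 2. Magnesium insertion or loss of HCl at the tertiary C–Cl bond during Grignard formation, erosion of enantiofacial control with the functionalised reagent, or incomplete O-silylation of the hindered magnesium enolate may occur. The fallback sets out from bromide 1 (with enone 3) and returns at 6, installing the chloride after the conjugate addition. Mg converts 1 into (4-methylpent-3-en-1-yl)magnesium bromide F5. The same catalytic addition to 3 gives the bromomagnesium enolate F6, which is trapped with Ac2O as the enol acetate (3S)-3-methyl-3-(4-methylpent-3-en-1-yl)cyclohex-1-en-1-yl acetate F7. HCl in CH2Cl2 at −40 °C adds to the remote trisubstituted alkene, giving (3S)-3-(4-chloro-4-methylpentyl)-3-methylcyclohex-1-en-1-yl acetate F8. MeLi (2 equiv, Et2O, −78 to 0 °C) cleaves the enol ester to the regiodefined lithium enolate F9, and TBSOTf silylates it to 6.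

Step 12. SN2 attack of the hindered, neopentyl-type C9 enolate on an unactivated primary iodide may be slow, allowing E2 loss of HI from 19 and self-condensation of the dienolate. The fallback sets out from iodide 19 and dienolate 20 and returns at 21, replacing substitution by carbonyl addition. Kornblum-type oxidation of 19 (Me3NO, DMSO, rt) gives the aldehyde (3R)-3-methyl-3-(triethylsilyloxy)pent-4-enal F10. Aldol addition of 20 to F10 at −78 °C, again on the α face of C9, gives the β-hydroxy ketone (9βH,13R)-11-hydroxy-13-(triethylsilyloxy)-17-norlabda-6,14-dien-8-one F11 (either C11 epimer serves). 1,1'-Thiocarbonyldiimidazole converts it into the O-(8-oxo-17-norlabda-6,14-dien-11-yl) imidazole-1-carbothioate F12. Barton–McCombie deoxygenation (Bu3SnH, AIBN, toluene, 80 °C) removes the C11 oxygen and gives 21.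

Further compounds
F1 | step 3 | [3-(2-methyl-1,3-dioxolan-2-yl)propyl]magnesium chloride | CC1(CCC[Mg]Cl)OCCO1
F2 | step 3 | (3S)-3-methyl-3-[3-(2-methyl-1,3-dioxolan-2-yl)propyl]cyclohexan-1-one | CC1(CCC[C@]2(C)CCCC(=O)C2)OCCO1
F3 | step 3 | (3R)-3-methyl-3-(4-oxopentyl)cyclohexan-1-one | CC(=O)CCC[C@]1(C)CCCC(=O)C1
F4 | step 3 | 4,10-dimethyl-decal-4-en-6-one (10β-CH3) | CC1=C2C(=O)CCC[C@@]2(C)CCC1
F5 | step 2 | (4-methylpent-3-en-1-yl)magnesium bromide | CC(C)=CCC[Mg]Br
F6 | step 2 | bromomagnesium (3S)-3-methyl-3-(4-methylpent-3-en-1-yl)cyclohex-1-en-1-olate | CC(C)=CCC[C@]1(C)CCCC(O[Mg]Br)=C1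
F7 | step 2 | (3S)-3-methyl-3-(4-methylpent-3-en-1-yl)cyclohex-1-en-1-yl acetate | CC(C)=CCC[C@]1(C)CCCC(OC(C)=O)=C1
F8 | step 2 | (3S)-3-(4-chloro-4-methylpentyl)-3-methylcyclohex-1-en-1-yl acetate | CC(C)(Cl)CCC[C@]1(C)CCCC(OC(C)=O)=C1
F9 | step 2 | lithium (3S)-3-(4-chloro-4-methylpentyl)-3-methylcyclohex-1-en-1-olate | CC(C)(Cl)CCC[C@]1(C)CCCC(O[Li])=C1
F10 | step 12 | (3R)-3-methyl-3-(triethylsilyloxy)pent-4-enal | C=C[C@](C)(O[Si](CC)(CC)CC)CC=O
F11 | step 12 | (9βH,13R)-11-hydroxy-13-(triethylsilyloxy)-17-norlabda-6,14-dien-8-one | C=C[C@](C)(O[Si](CC)(CC)CC)CC(O)[C@H]1[C@@]2(C)CCCC(C)(C)[C@@H]2C=CC1=O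
F12 | step 12 | O-[(9βH,13R)-8-oxo-13-(triethylsilyloxy)-17-norlabda-6,14-dien-11-yl] 1H-imidazole-1-carbothioate | C=C[C@](C)(O[Si](CC)(CC)CC)CC(OC(=S)n1ccnc1)[C@H]1[C@@]2(C)CCCC(C)(C)[C@@H]2C=CC1=O
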